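The hexasubstituted benzene ring (C1'–C6') is cut at C5'–C6' and C3'–C4' into two pieces. One is a 2-prenyl-3-silyloxycyclobutenone that carries the pyranone on a CH2 arm at C4; the other is a siloxyalkyne made from D-isoleucine. Their thermal Danheiser benzannulation sets all six substituents in one operation and exploits the alternating oxygens at C2', C4' and C6': two arrive as triisopropylsilyl ethers, and only C6'–OH is free for methylation. The side-chain stereocentre sits next to a triethylsilyl-protected carbinol, so nothing can enolise it before the penultimate oxidation. A fluoride-labile SEM group on the pyranone lets one fluoride treatment finish the synthesis.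

Key step: step 12

Remark: C1'–C6' are the benzene carbons of the target (C1' CH2 bridge, C2' OH, C3' prenyl, C4' OH, C5' acyl, C6' OMe); SEM = 2-(trimethylsilyl)ethoxymethyl.
Remark: the carbinol carbon derived from C2 of D-isoleucine ends as the ketone carbon, so its configuration (drawn R throughout) is immaterial; only C3 (R) reaches the target.

Step 1
Reactants: 1 ethyl 4-methylpent-3-enoate
Product: 4 5-methyl-1-(triisopropylsilyloxy)hex-4-en-1-yne, via lithium dibromoenolate 2 (not isolated), via lithium ynolate 3 (not isolated)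
Conditions: CH2Br2, lithium 2,2,6,6-tetramethylpiperidide, THF, −78 °C; LiN(SiMe3)2; n-BuLi, −78 → 0 °C; i-Pr3SiOTf, −78 → 0 °C
Reagents that add atoms: dibromomethane, BrCBr; triisopropylsilyl triflate, CC(C)[Si](C(C)C)(C(C)C)OS(=O)(=O)C(F)(F)F
Why: Kowalski ester homologation: dibromomethyllithium adds to the ester carbonyl faster than it deprotonates the allylic α-CH2, dibromoenolate 2 undergoes bromine–lithium exchange and 1,2-shift to ynolate 3, and the bulky silyl triflate silylates 3 on oxygen to a siloxyalkyne that should survive chromatography.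

Step 2
Reactants: 5 pentan-3-one
Product: 6 (Z)-3-(trimethylsilyloxy)pent-2-ene
Conditions: Me3SiOTf, Et3N, Et2O, 0 °C
Reagents that add atoms: trimethylsilyl triflate, C[Si](C)(C)OS(=O)(=O)C(F)(F)F
Why: Silyl enol ether formation by soft enolisation of a symmetrical ketone, so only one regioisomer can form; the alkene geometry (Z expected to dominate) is erased in step 3.

Step 3
Reactants: 6 (Z)-3-(trimethylsilyloxy)pent-2-ene; 7 malonyl dichloride
Product: 8 6-ethyl-4-hydroxy-5-methyl-2H-pyran-2-one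
Conditions: Et2O, −78 °C → rt
Reagents that add atoms: none
Why: Effenberger pyranone synthesis: the enol ether is C-acylated by one acyl chloride, the enol of the resulting 1,3-diketone is O-acylated by the other (lactonisation), and tautomerisation gives the 4-hydroxypyranone with ethyl at C6 and methyl at C5.

Step 4
Reactants: 8 6-ethyl-4-hydroxy-5-methyl-2H-pyran-2-one; 9 acrolein
Product: 10 7-ethyl-2-hydroxy-8-methyl-3,4-dihydro-2H,5H-pyrano[4,3-b]pyran-5-one
Conditions: Et3N (cat.), MeCN, 0 °C → rt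
Reagents that add atoms: none
Why: Michael addition of the vinylogous acid through C3, its only unsubstituted nucleophilic carbon, under tertiary-amine catalysis (no iminium, hence no Knoevenagel path); the adduct should rest as the six-membered cyclic hemiacetal.

Step 5
Reactants: 10 7-ethyl-2-hydroxy-8-methyl-3,4-dihydro-2H,5H-pyrano[4,3-b]pyran-5-one
Product: 12 3-(6-ethyl-5-methyl-2-oxo-4-{[2-(trimethylsilyl)ethoxy]methoxy}-2H-pyran-3-yl)propanal, via open-chain pyranolate 11 (not isolated)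
Conditions: SEMCl, i-Pr2NEt, CH2Cl2, 0 °C → rt
Reagents that add atoms: 2-(trimethylsilyl)ethoxymethyl chloride, C[Si](C)(C)CCOCCl
Why: Ring–chain tautomerism followed by O-alkoxymethylation: the base opens the hemiacetal because the open form is a far stronger acid, and pyranolate 11 is alkylated on O4 by the hard chloromethyl ether, leaving the aldehyde free; SEM is chosen because it survives base, heat and buffered HF and leaves with fluoride at the end.

Step 6
Reactants: 12 3-(6-ethyl-5-methyl-2-oxo-4-{[2-(trimethylsilyl)ethoxy]methoxy}-2H-pyran-3-yl)propanal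
Product: 13 3-(6-ethyl-5-methyl-2-oxo-4-{[2-(trimethylsilyl)ethoxy]methoxy}-2H-pyran-3-yl)propanoic acid
Conditions: NaClO2, NaH2PO4, 2-methylbut-2-ene, t-BuOH/H2O, 0 °C → rt
Reagents that add atoms: sodium chlorite, [Na+].[O-]Cl=O
Why: Pinnick oxidation is specific for aldehydes and runs in a buffered medium with a hypochlorite scavenger, so the pyranone, the SEM group and the silane should not be affected.

Step 7
Reactants: 13 3-(6-ethyl-5-methyl-2-oxo-4-{[2-(trimethylsilyl)ethoxy]methoxy}-2H-pyran-3-yl)propanoic acid; 4 5-methyl-1-(triisopropylsilyloxy)hex-4-en-1-yne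
Product: 16 4-[(6-ethyl-5-methyl-2-oxo-4-{[2-(trimethylsilyl)ethoxy]methoxy}-2H-pyran-3-yl)methyl]-2-(3-methylbut-2-en-1-yl)-3-(triisopropylsilyloxy)cyclobut-2-en-1-one, via acid chloride 14 (not isolated), via ketene 15 (not isolated)
Conditions: 1-chloro-N,N,2-trimethylprop-1-en-1-amine, CH2Cl2, 0 °C; then slow addition to 4 (1.3 equiv) and Et3N, CH2Cl2, rt
Reagents that add atoms: none
Why: The α-chloroenamine (Ghosez reagent) makes acid chloride 14 without HCl, triethylamine dehydrochlorinates it to monoalkylketene 15 at low stationary concentration, and 15 undergoes the known ketene–siloxyalkyne [2+2] cycloaddition, its carbonyl carbon bonding to the nucleophilic prenyl-bearing alkyne carbon, which fixes prenyl at C2 and the silyloxy group at C3.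

Step 8
Reactants: 17 D-isoleucine
Product: 18 (2R,3R)-2-hydroxy-3-methylpentanoic acid
Conditions: NaNO2, 1 M H2SO4, H2O, 0 °C → rt
Reagents that add atoms: water, O
Why: Diazotisation of an α-amino acid (hydroxy-deamination) goes with retention at C2 by double inversion through the α-lactone and does not touch C3.

Step 9
Reactants: 18 (2R,3R)-2-hydroxy-3-methylpentanoic acid
Product: 19 methyl (2R,3R)-2-hydroxy-3-methylpentanoate
Conditions: MeOH, H2SO4 (cat.), reflux
Reagents that add atoms: methanol, CO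
Why: Fischer esterification under acid catalysis, with no risk to the C3 stereocentre.

Step 10
Reactants: 19 methyl (2R,3R)-2-hydroxy-3-methylpentanoate
Product: 20 methyl (2R,3R)-3-methyl-2-(triethylsilyloxy)pentanoate
Conditions: Et3SiCl, imidazole, DMF, 0 °C → rt
Reagents that add atoms: chlorotriethylsilane, CC[Si](CC)(CC)Cl
Why: Routine silylation of a secondary alcohol with a silyl chloride and imidazole; triethylsilyl is chosen because acidic fluoride later removes it from an alkyl oxygen in the presence of aryl triisopropylsilyl ethers.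

Step 11
Reactants: 20 methyl (2R,3R)-3-methyl-2-(triethylsilyloxy)pentanoate
Product: 23 (3R,4R)-4-methyl-3-(triethylsilyloxy)-1-(triisopropylsilyloxy)hex-1-yne, via lithium dibromoenolate 21 (not isolated), via lithium ynolate 22 (not isolated)
Conditions: CH2Br2, lithium 2,2,6,6-tetramethylpiperidide, THF, −78 °C; LiN(SiMe3)2; n-BuLi, −78 → 0 °C; i-Pr3SiOTf, −78 → 0 °C
Reagents that add atoms: dibromomethane, BrCBr; triisopropylsilyl triflate, CC(C)[Si](C(C)C)(C(C)C)OS(=O)(=O)C(F)(F)F
Why: Kowalski ester homologation as in step 1; C4 is not acidic and keeps its R configuration, while the carbinol centre C3 is destined to become the ketone carbon.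

Step 12
Reactants: 16 4-[(6-ethyl-5-methyl-2-oxo-4-{[2-(trimethylsilyl)ethoxy]methoxy}-2H-pyran-3-yl)methyl]-2-(3-methylbut-2-en-1-yl)-3-(triisopropylsilyloxy)cyclobut-2-en-1-one; 23 (3R,4R)-4-methyl-3-(triethylsilyloxy)-1-(triisopropylsilyloxy)hex-1-yne
Product: 28 6-ethyl-3-({2-hydroxy-3-[(1R,2R)-2-methyl-1-(triethylsilyloxy)butyl]-5-(3-methylbut-2-en-1-yl)-4,6-bis(triisopropylsilyloxy)phenyl}methyl)-5-methyl-4-{[2-(trimethylsilyl)ethoxy]methoxy}-2H-pyran-2-one, via vinylketene 24 (not isolated), via vinylcyclobutenone 25 (not isolated), via dienylketene 26 (not isolated), via cyclohexadienone 27 (not isolated)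
Conditions: 23 (1.5 equiv), toluene (degassed), 80 → 110 °C, sealed tube, Ar
Reagents that add atoms: none
Why: Heating opens 16 by four-electron electrocyclic ring opening (pyranonylmethyl group turning outward, which also blocks a 1,5-hydrogen shift) to vinylketene 24, whose carbonyl carbon is attacked by the nucleophilic carbinol-bearing carbon of 23 in a regiospecific [2+2] cycloaddition to 25; 25 opens to dienylketene 26, which closes to dienone 27 and tautomerises to the phenol. This is the Danheiser benzannulation in its siloxyalkyne form, known to give resorcinol monosilyl ethers. The benzene ring is closed by a thermal disrotatory six-electron electrocyclisation of the dienylketene (C6'–C1' bond), a six-membered closure that is geometrically unconstrained once the central alkene is cis. No stereocentre is created; the side-chain centre is not enolisable and the carbinol centre is later oxidised. The step needs full regiocontrol and differentiation of the three oxygens: the polarity of the ynol ether puts the side chain at C5' next to the former ketene carbonyl C6', which alone emerges as a free hydroxyl, while C2' and C4' keep their silyl groups. The demand is mainly steric, so the alkyne is used in excess and the temperature is raised only after the cyclobutenone has been consumed.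

Step 13
Reactants: 28 6-ethyl-3-({2-hydroxy-3-[(1R,2R)-2-methyl-1-(triethylsilyloxy)butyl]-5-(3-methylbut-2-en-1-yl)-4,6-bis(triisopropylsilyloxy)phenyl}methyl)-5-methyl-4-{[2-(trimethylsilyl)ethoxy]methoxy}-2H-pyran-2-one
Product: 29 6-ethyl-3-({2-methoxy-3-[(1R,2R)-2-methyl-1-(triethylsilyloxy)butyl]-5-(3-methylbut-2-en-1-yl)-4,6-bis(triisopropylsilyloxy)phenyl}methyl)-5-methyl-4-{[2-(trimethylsilyl)ethoxy]methoxy}-2H-pyran-2-one
Conditions: MeI, K2CO3, acetone, 45 °C
Reagents that add atoms: iodomethane, CI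
Why: Williamson O-methylation of the only free phenol (C6'–OH); the pyranone oxygen is blocked, K2CO3 in acetone should not cleave silyl ethers, and silyl transfer from the neighbouring carbinol oxygen to the more stable phenoxide has no driving force.

Step 14
Reactants: 29 6-ethyl-3-({2-methoxy-3-[(1R,2R)-2-methyl-1-(triethylsilyloxy)butyl]-5-(3-methylbut-2-en-1-yl)-4,6-bis(triisopropylsilyloxy)phenyl}methyl)-5-methyl-4-{[2-(trimethylsilyl)ethoxy]methoxy}-2H-pyran-2-one
Product: 30 6-ethyl-3-({3-[(1R,2R)-1-hydroxy-2-methylbutyl]-2-methoxy-5-(3-methylbut-2-en-1-yl)-4,6-bis(triisopropylsilyloxy)phenyl}methyl)-5-methyl-4-{[2-(trimethylsilyl)ethoxy]methoxy}-2H-pyran-2-one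
Conditions: HF·pyridine, pyridine, THF, 0 °C → rt
Reagents that add atoms: none
Why: Selective desilylation: under acidic fluoride, silyl ethers of alcohols cleave faster than aryl silyl ethers (the reverse of basic fluoride) and triethylsilyl far faster than triisopropylsilyl, while SEM needs unbuffered fluoride, so only the carbinol should be freed; the pyridine buffer avoids ionisation at the electron-rich benzylic position.

Step 15
Reactants: 30 6-ethyl-3-({3-[(1R,2R)-1-hydroxy-2-methylbutyl]-2-methoxy-5-(3-methylbut-2-en-1-yl)-4,6-bis(triisopropylsilyloxy)phenyl}methyl)-5-methyl-4-{[2-(trimethylsilyl)ethoxy]methoxy}-2H-pyran-2-one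
Product: 31 6-ethyl-3-({2-methoxy-3-[(2R)-2-methylbutanoyl]-5-(3-methylbut-2-en-1-yl)-4,6-bis(triisopropylsilyloxy)phenyl}methyl)-5-methyl-4-{[2-(trimethylsilyl)ethoxy]methoxy}-2H-pyran-2-one
Conditions: Dess–Martin periodinane, pyridine, CH2Cl2, 0 °C → rt
Reagents that add atoms: none
Why: Dess–Martin oxidation of a hindered secondary benzylic alcohol under buffered, non-basic conditions; the di-ortho-substituted aryl ketone is twisted and should not enolise, so the α-stereocentre, exposed here for the first time, should be kept.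

Step 16
Reactants: 31 6-ethyl-3-({2-methoxy-3-[(2R)-2-methylbutanoyl]-5-(3-methylbut-2-en-1-yl)-4,6-bis(triisopropylsilyloxy)phenyl}methyl)-5-methyl-4-{[2-(trimethylsilyl)ethoxy]methoxy}-2H-pyran-2-one
Product: 32 6-ethyl-3-({2,4-dihydroxy-6-methoxy-5-[(2R)-2-methylbutanoyl]-3-(3-methylbut-2-en-1-yl)phenyl}methyl)-4-hydroxy-5-methyl-2H-pyran-2-one
Conditions: n-Bu4NF, THF, 0 °C → rt, Ar; AcOH quench
Reagents that add atoms: none
Why: Global fluoride deprotection: fluoride cleaves both aryl Si–O bonds and fragments the SEM group (β-elimination to ethene, formaldehyde and Me3SiF), and the phenoxide/pyranolate formed is a vinylogous carboxylate that deactivates the ketone α-proton, so epimerisation is not expected; the fully substituted ring offers formaldehyde no site of attack.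

Compound list
1 | ethyl 4-methylpent-3-enoate | CCOC(=O)CC=C(C)C | starting material
2 | lithium 1,1-dibromo-5-methylhexa-1,4-dien-2-olate | [Li+].[O-]C(=C(Br)Br)CC=C(C)C | intermediate
3 | lithium 5-methylhex-4-en-1-yn-1-olate | [Li+].[O-]C#CCC=C(C)C | intermediate
4 | 5-methyl-1-(triisopropylsilyloxy)hex-4-en-1-yne | CC(C)=CCC#CO[Si](C(C)C)(C(C)C)C(C)C | intermediate
5 | pentan-3-one | CCC(=O)CC | starting material
6 | (Z)-3-(trimethylsilyloxy)pent-2-ene | C/C=C(\O[Si](C)(C)C)CC | intermediate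
7 | malonyl dichloride | O=C(Cl)CC(=O)Cl | starting material
8 | 6-ethyl-4-hydroxy-5-methyl-2H-pyran-2-one | CCc1oc(=O)cc(O)c1C | intermediate
9 | acrolein | C=CC=O | starting material
10 | 7-ethyl-2-hydroxy-8-methyl-3,4-dihydro-2H,5H-pyrano[4,3-b]pyran-5-one (racemic hemiacetal) | CCc1oc(=O)c2c(c1C)OC(O)CC2 | intermediate
11 | N-ethyldiisopropylammonium 6-ethyl-5-methyl-2-oxo-3-(3-oxopropyl)-2H-pyran-4-olate | CCc1oc(=O)c(CCC=O)c([O-])c1C.CC[NH+](C(C)C)C(C)C | intermediate
12 | 3-(6-ethyl-5-methyl-2-oxo-4-{[2-(trimethylsilyl)ethoxy]methoxy}-2H-pyran-3-yl)propanal | CCc1oc(=O)c(CCC=O)c(OCOCC[Si](C)(C)C)c1C | intermediate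
13 | 3-(6-ethyl-5-methyl-2-oxo-4-{[2-(trimethylsilyl)ethoxy]methoxy}-2H-pyran-3-yl)propanoic acid | CCc1oc(=O)c(CCC(=O)O)c(OCOCC[Si](C)(C)C)c1C | intermediate
14 | 3-(6-ethyl-5-methyl-2-oxo-4-{[2-(trimethylsilyl)ethoxy]methoxy}-2H-pyran-3-yl)propanoyl chloride | CCc1oc(=O)c(CCC(=O)Cl)c(OCOCC[Si](C)(C)C)c1C | intermediate
15 | 6-ethyl-5-methyl-3-(3-oxoprop-2-en-1-yl)-4-{[2-(trimethylsilyl)ethoxy]methoxy}-2H-pyran-2-one (monoalkylketene) | CCc1oc(=O)c(CC=C=O)c(OCOCC[Si](C)(C)C)c1C | intermediate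
16 | 4-[(6-ethyl-5-methyl-2-oxo-4-{[2-(trimethylsilyl)ethoxy]methoxy}-2H-pyran-3-yl)methyl]-2-(3-methylbut-2-en-1-yl)-3-(triisopropylsilyloxy)cyclobut-2-en-1-one (racemic at C4, a centre lost on aromatisation) | O=C1C(CC=C(C)C)=C(O[Si](C(C)C)(C(C)C)C(C)C)C1Cc1c(OCOCC[Si](C)(C)C)c(C)c(CC)oc1=O | intermediate
17 | D-isoleucine, (2R,3R)-2-amino-3-methylpentanoic acid | CC[C@@H](C)[C@@H](N)C(=O)O | starting material
18 | (2R,3R)-2-hydroxy-3-methylpentanoic acid | CC[C@@H](C)[C@@H](O)C(=O)O | intermediate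
19 | methyl (2R,3R)-2-hydroxy-3-methylpentanoate | CC[C@@H](C)[C@@H](O)C(=O)OC | intermediate
20 | methyl (2R,3R)-3-methyl-2-(triethylsilyloxy)pentanoate | CC[C@@H](C)[C@@H](O[Si](CC)(CC)CC)C(=O)OC | intermediate
21 | lithium (3R,4R)-1,1-dibromo-4-methyl-3-(triethylsilyloxy)hex-1-en-2-olate | [Li+].[O-]C(=C(Br)Br)[C@H](O[Si](CC)(CC)CC)[C@H](C)CC | intermediate
22 | lithium (3R,4R)-4-methyl-3-(triethylsilyloxy)hex-1-yn-1-olate | [Li+].[O-]C#C[C@H](O[Si](CC)(CC)CC)[C@H](C)CC | intermediate
23 | (3R,4R)-4-methyl-3-(triethylsilyloxy)-1-(triisopropylsilyloxy)hex-1-yne | CC(C)[Si](C(C)C)(C(C)C)OC#C[C@H](O[Si](CC)(CC)CC)[C@H](C)CC | intermediate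
24 | vinylketene from ring opening of 16: 6-ethyl-5-methyl-3-[(2Z)-4-(3-methylbut-2-en-1-yl)-5-oxo-3-(triisopropylsilyloxy)penta-2,4-dien-1-yl]-4-{[2-(trimethylsilyl)ethoxy]methoxy}-2H-pyran-2-one | O=C=C(CC=C(C)C)/C(O[Si](C(C)C)(C(C)C)C(C)C)=C/Cc1c(OCOCC[Si](C)(C)C)c(C)c(CC)oc1=O | intermediate
25 | [2+2] adduct of 24 and 23: cyclobut-2-en-1-one with the (1R,2R)-2-methyl-1-(triethylsilyloxy)butyl group at C2, triisopropylsilyloxy at C3, and at C4 both prenyl and the (Z)-1-(triisopropylsilyloxy)-3-(pyranonyl)prop-1-enyl group (mixture at C4) | O=C1C([C@H](O[Si](CC)(CC)CC)[C@H](C)CC)=C(O[Si](C(C)C)(C(C)C)C(C)C)C1(CC=C(C)C)/C(O[Si](C(C)C)(C(C)C)C(C)C)=C/Cc1c(OCOCC[Si](C)(C)C)c(C)c(CC)oc1=O | intermediate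
26 | dienylketene from ring opening of 25: O=C=C(side chain)–C(OSi-i-Pr3)=C(prenyl)–C(OSi-i-Pr3)=CH–CH2–pyranone, central alkene cis | O=C=C([C@H](O[Si](CC)(CC)CC)[C@H](C)CC)/C(O[Si](C(C)C)(C(C)C)C(C)C)=C(CC=C(C)C)\C(O[Si](C(C)C)(C(C)C)C(C)C)=C\Cc1c(OCOCC[Si](C)(C)C)c(C)c(CC)oc1=O | intermediate
27 | cyclohexa-2,4-dien-1-one from electrocyclisation of 26 (keto tautomer of 28, mixture at C6) | O=C1C([C@H](O[Si](CC)(CC)CC)[C@H](C)CC)=C(O[Si](C(C)C)(C(C)C)C(C)C)C(CC=C(C)C)=C(O[Si](C(C)C)(C(C)C)C(C)C)C1Cc1c(OCOCC[Si](C)(C)C)c(C)c(CC)oc1=O | intermediate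
28 | 6-ethyl-3-({2-hydroxy-3-[(1R,2R)-2-methyl-1-(triethylsilyloxy)butyl]-5-(3-methylbut-2-en-1-yl)-4,6-bis(triisopropylsilyloxy)phenyl}methyl)-5-methyl-4-{[2-(trimethylsilyl)ethoxy]methoxy}-2H-pyran-2-one | CCc1oc(=O)c(Cc2c(O[Si](C(C)C)(C(C)C)C(C)C)c(CC=C(C)C)c(O[Si](C(C)C)(C(C)C)C(C)C)c([C@H](O[Si](CC)(CC)CC)[C@H](C)CC)c2O)c(OCOCC[Si](C)(C)C)c1C | intermediate
29 | 6-ethyl-3-({2-methoxy-3-[(1R,2R)-2-methyl-1-(triethylsilyloxy)butyl]-5-(3-methylbut-2-en-1-yl)-4,6-bis(triisopropylsilyloxy)phenyl}methyl)-5-methyl-4-{[2-(trimethylsilyl)ethoxy]methoxy}-2H-pyran-2-one | CCc1oc(=O)c(Cc2c(O[Si](C(C)C)(C(C)C)C(C)C)c(CC=C(C)C)c(O[Si](C(C)C)(C(C)C)C(C)C)c([C@H](O[Si](CC)(CC)CC)[C@H](C)CC)c2OC)c(OCOCC[Si](C)(C)C)c1C | intermediate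
30 | 6-ethyl-3-({3-[(1R,2R)-1-hydroxy-2-methylbutyl]-2-methoxy-5-(3-methylbut-2-en-1-yl)-4,6-bis(triisopropylsilyloxy)phenyl}methyl)-5-methyl-4-{[2-(trimethylsilyl)ethoxy]methoxy}-2H-pyran-2-one | CCc1oc(=O)c(Cc2c(O[Si](C(C)C)(C(C)C)C(C)C)c(CC=C(C)C)c(O[Si](C(C)C)(C(C)C)C(C)C)c([C@H](O)[C@H](C)CC)c2OC)c(OCOCC[Si](C)(C)C)c1C | intermediate
31 | 6-ethyl-3-({2-methoxy-3-[(2R)-2-methylbutanoyl]-5-(3-methylbut-2-en-1-yl)-4,6-bis(triisopropylsilyloxy)phenyl}methyl)-5-methyl-4-{[2-(trimethylsilyl)ethoxy]methoxy}-2H-pyran-2-one | CCc1oc(=O)c(Cc2c(O[Si](C(C)C)(C(C)C)C(C)C)c(CC=C(C)C)c(O[Si](C(C)C)(C(C)C)C(C)C)c(C(=O)[C@H](C)CC)c2OC)c(OCOCC[Si](C)(C)C)c1C | intermediate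
32 | 6-ethyl-3-({2,4-dihydroxy-6-methoxy-5-[(2R)-2-methylbutanoyl]-3-(3-methylbut-2-en-1-yl)phenyl}methyl)-4-hydroxy-5-methyl-2H-pyran-2-one | CCc1oc(=O)c(Cc2c(O)c(CC=C(C)C)c(O)c(C(=O)[C@H](C)CC)c2OC)c(O)c1C | target

Total step count: 16. Longest linear sequence: 11 steps (5 → 6 → 8 → 10 → 12 → 13 → 16 → 28 → 29 → 30 → 31 → 32; steps 2–7 and 12–16).

Steps most likely to fail

Step 12. The branched siloxyalkyne may add to the crowded vinylketene too slowly, so that ketene dimerisation, O-acylation of the product phenol by the ketene, or a stalled electrocyclisation at the substituted ring terminus take over. The fallback sets out from 4 and 23 (with 8) and returns at 32; the pyranone arm is left out of the annulation and the CH2 bridge is made last. Ketene gas with 4 (CH2Cl2, 0 °C) should give 2-(3-methylbut-2-en-1-yl)-3-(triisopropylsilyloxy)cyclobut-2-en-1-one F1. Its benzannulation with 23 (toluene, 80–110 °C) closes only a pentasubstituted ring, well within known scope, to 2-[(1R,2R)-2-methyl-1-(triethylsilyloxy)butyl]-4-(3-methylbut-2-en-1-yl)-3,5-bis(triisopropylsilyloxy)phenol F2. The reagents of steps 13–16 then lead through triethyl{(1R,2R)-1-[6-methoxy-3-(3-methylbut-2-en-1-yl)-2,4-bis(triisopropylsilyloxy)phenyl]-2-methylbutoxy}silane F3, (1R,2R)-1-[6-methoxy-3-(3-methylbut-2-en-1-yl)-2,4-bis(triisopropylsilyloxy)phenyl]-2-methylbutan-1-ol F4 and (2R)-1-[6-methoxy-3-(3-methylbut-2-en-1-yl)-2,4-bis(triisopropylsilyloxy)phenyl]-2-methylbutan-1-one F5 to (2R)-1-[2,4-dihydroxy-6-methoxy-3-(3-methylbut-2-en-1-yl)phenyl]-2-methylbutan-1-one F6. Pyranone 8 and dimethylmethylideneammonium iodide give the Mannich base 3-[(dimethylamino)methyl]-6-ethyl-4-hydroxy-5-methyl-2H-pyran-2-one F7. On warming with F6 it loses dimethylamine to 6-ethyl-5-methyl-3-methylidene-2H-pyran-2,4(3H)-dione F8, which F6 should capture at its only free ring carbon (C1') in a Michael-type Friedel–Crafts alkylation, giving 32.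

Step 7. The monoalkylketene may dimerise or acylate its own precursor faster than it meets the alkyne, a path that amines and their hydrochlorides promote, and the acid chloride may lactonise onto the pyranone oxygen with loss of the SEM group. The fallback sets out from 12 and returns at 16 through ketene 15; it generates the ketene reductively and without amine (Staudinger zinc dehalogenation of an α-haloacyl halide). Organocatalytic α-chlorination of 12 (N-chlorosuccinimide, DL-proline, CH2Cl2) should give 2-chloro-3-(6-ethyl-5-methyl-2-oxo-4-{[2-(trimethylsilyl)ethoxy]methoxy}-2H-pyran-3-yl)propanal F9. Pinnick oxidation gives 2-chloro-3-(6-ethyl-5-methyl-2-oxo-4-{[2-(trimethylsilyl)ethoxy]methoxy}-2H-pyran-3-yl)propanoic acid F10, and the α-chloroenamine of step 7 gives 2-chloro-3-(6-ethyl-5-methyl-2-oxo-4-{[2-(trimethylsilyl)ethoxy]methoxy}-2H-pyran-3-yl)propanoyl chloride F11. Slow addition of F11 to activated Zn (Zn–Cu couple) and 4 in Et2O/1,2-dimethoxyethane, the latter to bind ZnCl2, should release 15, which closes with 4 to 16.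

Step 11. Addition of dibromomethyllithium to the hindered, α-branched α-silyloxy ester may be slow, and the alkoxide intermediates may shift or lose the silyl group before the ynolate forms. The fallback sets out from 20 and returns at ynolate 22; the ynolate is made by oxidation of an acetylide instead of ester homologation. i-Bu2AlH (CH2Cl2, −78 °C) should reduce 20 to (2R,3R)-3-methyl-2-(triethylsilyloxy)pentanal F12. CBr4/PPh3 (CH2Cl2, 0 °C, Corey–Fuchs) gives (3R,4R)-1,1-dibromo-4-methyl-3-(triethylsilyloxy)hex-1-ene F13, and n-BuLi (2 equiv, THF, −78 °C) gives lithium (3R,4R)-4-methyl-3-(triethylsilyloxy)hex-1-yn-1-ide F14. Oxidation of F14 with t-BuOOLi (THF, −78 → 0 °C) should give 22, which is silylated with i-Pr3SiOTf as in step 11 to 23.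

Further compounds
F1 | step 12 | 2-(3-methylbut-2-en-1-yl)-3-(triisopropylsilyloxy)cyclobut-2-en-1-one | O=C1CC(O[Si](C(C)C)(C(C)C)C(C)C)=C1CC=C(C)C
F2 | step 12 | 2-[(1R,2R)-2-methyl-1-(triethylsilyloxy)butyl]-4-(3-methylbut-2-en-1-yl)-3,5-bis(triisopropylsilyloxy)phenol | Oc1cc(O[Si](C(C)C)(C(C)C)C(C)C)c(CC=C(C)C)c(O[Si](C(C)C)(C(C)C)C(C)C)c1[C@H](O[Si](CC)(CC)CC)[C@H](C)CC
F3 | step 12 | triethyl{(1R,2R)-1-[6-methoxy-3-(3-methylbut-2-en-1-yl)-2,4-bis(triisopropylsilyloxy)phenyl]-2-methylbutoxy}silane | COc1cc(O[Si](C(C)C)(C(C)C)C(C)C)c(CC=C(C)C)c(O[Si](C(C)C)(C(C)C)C(C)C)c1[C@H](O[Si](CC)(CC)CC)[C@H](C)CC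
F4 | step 12 | (1R,2R)-1-[6-methoxy-3-(3-methylbut-2-en-1-yl)-2,4-bis(triisopropylsilyloxy)phenyl]-2-methylbutan-1-ol | COc1cc(O[Si](C(C)C)(C(C)C)C(C)C)c(CC=C(C)C)c(O[Si](C(C)C)(C(C)C)C(C)C)c1[C@H](O)[C@H](C)CC
F5 | step 12 | (2R)-1-[6-methoxy-3-(3-methylbut-2-en-1-yl)-2,4-bis(triisopropylsilyloxy)phenyl]-2-methylbutan-1-one | COc1cc(O[Si](C(C)C)(C(C)C)C(C)C)c(CC=C(C)C)c(O[Si](C(C)C)(C(C)C)C(C)C)c1C(=O)[C@H](C)CC
F6 | step 12 | (2R)-1-[2,4-dihydroxy-6-methoxy-3-(3-methylbut-2-en-1-yl)phenyl]-2-methylbutan-1-one | COc1cc(O)c(CC=C(C)C)c(O)c1C(=O)[C@H](C)CC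
F7 | step 12 | 3-[(dimethylamino)methyl]-6-ethyl-4-hydroxy-5-methyl-2H-pyran-2-one | CCc1oc(=O)c(CN(C)C)c(O)c1C
F8 | step 12 | 6-ethyl-5-methyl-3-methylidene-2H-pyran-2,4(3H)-dione | CCC1=C(C)C(=O)C(=C)C(=O)O1
F9 | step 7 | 2-chloro-3-(6-ethyl-5-methyl-2-oxo-4-{[2-(trimethylsilyl)ethoxy]methoxy}-2H-pyran-3-yl)propanal (racemic) | CCc1oc(=O)c(CC(Cl)C=O)c(OCOCC[Si](C)(C)C)c1C
F10 | step 7 | 2-chloro-3-(6-ethyl-5-methyl-2-oxo-4-{[2-(trimethylsilyl)ethoxy]methoxy}-2H-pyran-3-yl)propanoic acid (racemic) | CCc1oc(=O)c(CC(Cl)C(=O)O)c(OCOCC[Si](C)(C)C)c1C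
F11 | step 7 | 2-chloro-3-(6-ethyl-5-methyl-2-oxo-4-{[2-(trimethylsilyl)ethoxy]methoxy}-2H-pyran-3-yl)propanoyl chloride (racemic) | CCc1oc(=O)c(CC(Cl)C(=O)Cl)c(OCOCC[Si](C)(C)C)c1C
F12 | step 11 | (2R,3R)-3-methyl-2-(triethylsilyloxy)pentanal | CC[C@@H](C)[C@@H](O[Si](CC)(CC)CC)C=O
F13 | step 11 | (3R,4R)-1,1-dibromo-4-methyl-3-(triethylsilyloxy)hex-1-ene | CC[C@@H](C)[C@@H](O[Si](CC)(CC)CC)C=C(Br)Br
F14 | step 11 | lithium (3R,4R)-4-methyl-3-(triethylsilyloxy)hex-1-yn-1-ide | [Li+].[C-]#C[C@H](O[Si](CC)(CC)CC)[C@H](C)CC
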